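**Retrosynthetic overview**

- Agecorynin F is traced back to 5,6-dihydroxy-7,2',3',4',5'-pentamethoxyflavone by methylation of O6 in the last step; the C5 hydroxyl, hydrogen-bonded to the C4 carbonyl, stays free.
- Feature used: ring A carries adjacent oxygens on C5 and C6, and C8a (the carbon bonded to O1) is para to the C6 oxygen and, through C4a, β to C5. The C5,C6-o-quinone is therefore an acceptor at C8a.
- Key disconnection O1–C8a: ring C closes when a ring A catechol 1,3-diketone is oxidized at an anode and the enol oxygen on C2 adds to C8a.
- The diketone is cut at C2–C3: C-acylation of polylithiated 2,3-dihydroxy-4-methoxyacetophenone with 2,3,4,5-tetramethoxybenzoyl chloride, which comes from 1,2,3,4-tetramethoxybenzene by ortho-lithiation/carboxylation.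
- Ring order: rings A and B are bought; ring C is the only ring made, in the key step.

Key step: step 4

Remark: 1,2,3,4-tetramethoxybenzene and 2,3-dihydroxy-4-methoxyacetophenone are taken as purchasable; ring positions are given in flavone numbering, also for open-chain compounds, and diketones are drawn as keto tautomers although they should exist mainly as chelated enols.

**Route**

Step 1
Reactants: 1 1,2,3,4-tetramethoxybenzene
Product: 3 2,3,4,5-tetramethoxybenzoic acid, via 2,3,4,5-tetramethoxyphenyllithium 2 (not isolated)
Conditions: n-BuLi (1.2 equiv), TMEDA (1.2 equiv), THF, 0 °C; then CO2, −78 °C to rt; aq. HCl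
Reagents that add atoms: carbon dioxide, O=C=O; n-butyllithium, [Li]CCCC (gives only the lithium of intermediate 2)
Why: Directed ortho-metalation, in which a methoxy oxygen guides the TMEDA-activated base to the flanking ring C–H (the two free positions are equivalent by symmetry), followed by carboxylation of the aryllithium.

Step 2
Reactants: 3 2,3,4,5-tetramethoxybenzoic acid
Product: 4 2,3,4,5-tetramethoxybenzoyl chloride
Conditions: (COCl)2 (1.3 equiv), DMF (cat.), CH2Cl2, 0 °C to rt; evaporate and use crude
Reagents that add atoms: oxalyl chloride, O=C(Cl)C(=O)Cl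
Why: Acid chloride formation through the chloroiminium species made from DMF, conditions to which aryl methyl ethers are inert.

Step 3
Reactants: 4 2,3,4,5-tetramethoxybenzoyl chloride; 5 2,3-dihydroxy-4-methoxyacetophenone
Product: 7 1-(2,3-dihydroxy-4-methoxyphenyl)-3-(2,3,4,5-tetramethoxyphenyl)propane-1,3-dione, via trilithiated acetophenone 6 (not isolated)
Conditions: 5, LiN(SiMe3)2 (4.2 equiv), THF, −78 to −10 °C; then 4 (1.0 equiv), THF, −78 °C to rt; cold aq. HCl to pH 4, Ar
Reagents that add atoms: lithium bis(trimethylsilyl)amide, [Li]N([Si](C)(C)C)[Si](C)(C)C (gives only the lithium of intermediate 6)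
Why: Claisen-type C-acylation of a ketone lithium enolate by an aroyl chloride, in which both phenols are held as lithium phenoxides, the enolate carbon of trianion 6 is the most nucleophilic site at −78 °C, and the fourth equivalent of base takes up the acidic diketone proton so that unreacted enolate is not quenched.

Step 4
Reactants: 7 1-(2,3-dihydroxy-4-methoxyphenyl)-3-(2,3,4,5-tetramethoxyphenyl)propane-1,3-dione
Product: 9 5,6-dihydroxy-7,2',3',4',5'-pentamethoxyflavone, via acyl o-quinone 8 (not isolated)
Conditions: graphite-felt anode, Pt cathode, divided cell, controlled potential at the first anodic wave of 7 (expected near +0.45 V vs Ag/AgCl), MeCN/0.2 M aq. NaH2PO4–Na2HPO4 (pH 6.5) 1:1, 5 mM, N2, rt, 2.1 F/mol; then aq. Na2S2O4 wash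
Reagents that add atoms: none
Why: Proposed new method: two-electron, two-proton oxidation of the catechol of 7 should give the 3-acyl-o-quinone 8, in which the ring carbon that becomes C8a is β to the quinone carbonyl at C5 (through C4a), β to the C4 ketone and para to the C6 oxygen. The enol oxygen on C2 then adds to this carbon (oxa-Michael addition) and enolization of the adduct restores aromatic ring A as the 5,6-dihydroxyflavone 9, the two electrons ending as H2 at the cathode. The closest known reaction type is the anodic oxidation of catechols to o-quinones in the presence of 1,3-dicarbonyl compounds, where Michael addition and a final enol-oxygen closure onto the re-oxidized quinone give benzofurans; here the dicarbonyl is already tethered through the acyl group, so the oxygen closure comes first and forms a pyranone. Ring C closes in the 6-endo-trig mode (O1 onto C8a of the C4a=C8a bond) and no stereocenter is formed. The step needs C–O bond formation at C8a only and oxidation of ring A only: the tether lets the enol oxygen reach C8a alone through a six-membered transition state, the catechol is oxidized well below the potential at which the tetramethoxyphenyl ring or the enol would react, and the near-neutral buffer keeps the acid-catalyzed cyclodehydration through the C5 hydroxyl (which would give the isomeric 8-hydroxy-7-methoxyflavone) slow. Any product oxidized further at the anode should act as a mediator toward unreacted 7, and what remains of it is returned to 9 by the Na2S2O4 wash.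

Step 5
Reactants: 9 5,6-dihydroxy-7,2',3',4',5'-pentamethoxyflavone
Product: 10 agecorynin F (5-hydroxy-6,7,2',3',4',5'-hexamethoxyflavone)
Conditions: MeI (1.1 equiv), K2CO3 (1.2 equiv), degassed acetone, rt to 40 °C, Ar
Reagents that add atoms: iodomethane, CI
Why: Williamson ether synthesis in which the C6 hydroxyl is the free, more acidic phenol while the C5 hydroxyl is locked in a hydrogen bond to the C4 carbonyl, so one equivalent of electrophile with a weak base should methylate O6 only.

**Compound list**

1 | 1,2,3,4-tetramethoxybenzene | COc1ccc(OC)c(OC)c1OC | starting material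
2 | 2,3,4,5-tetramethoxyphenyllithium | [Li]c1cc(OC)c(OC)c(OC)c1OC | intermediate
3 | 2,3,4,5-tetramethoxybenzoic acid | COc1cc(C(=O)O)c(OC)c(OC)c1OC | intermediate
4 | 2,3,4,5-tetramethoxybenzoyl chloride | COc1cc(C(=O)Cl)c(OC)c(OC)c1OC | intermediate
5 | 2,3-dihydroxy-4-methoxyacetophenone | COc1ccc(C(C)=O)c(O)c1O | starting material
6 | trilithiated 2,3-dihydroxy-4-methoxyacetophenone (dilithium phenoxide, lithium enolate) | [Li]Oc1c(O[Li])c(OC)ccc1C(=C)O[Li] | intermediate
7 | 1-(2,3-dihydroxy-4-methoxyphenyl)-3-(2,3,4,5-tetramethoxyphenyl)propane-1,3-dione | COc1ccc(C(=O)CC(=O)c2cc(OC)c(OC)c(OC)c2OC)c(O)c1O | intermediate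
8 | 3-methoxy-6-[3-oxo-3-(2,3,4,5-tetramethoxyphenyl)propanoyl]cyclohexa-3,5-diene-1,2-dione | COC1=CC=C(C(=O)CC(=O)c2cc(OC)c(OC)c(OC)c2OC)C(=O)C1=O | intermediate
9 | 5,6-dihydroxy-7,2',3',4',5'-pentamethoxyflavone | COc1cc(-c2cc(=O)c3c(O)c(O)c(OC)cc3o2)c(OC)c(OC)c1OC | intermediate
10 | agecorynin F (5-hydroxy-6,7,2',3',4',5'-hexamethoxyflavone) | COc1cc(-c2cc(=O)c3c(O)c(OC)c(OC)cc3o2)c(OC)c(OC)c1OC | target

**Count**

Total steps: 5. Longest linear sequence: 5 steps (1 → 3 → 4 → 7 → 9 → 10); acetophenone 5 enters at step 3.

**Steps most likely to fail**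

Step 4 (proposed new method). The o-quinone may be consumed by intermolecular paths (addition of water, attack by the enol of a second molecule) faster than the 6-endo closure, or the diketone may cyclodehydrate through the C5 hydroxyl before it is oxidized. The fallback uses known chemistry, sets out from acid chloride 4 and comes back to the route at target 10.
- The dilithium phenoxide-enolate of commercially available 6'-hydroxy-2',3',4'-trimethoxyacetophenone F1 (LiN(SiMe3)2, 3.1 equiv, THF, −78 to −10 °C) would be C-acylated with 4 to give 1-(6-hydroxy-2,3,4-trimethoxyphenyl)-3-(2,3,4,5-tetramethoxyphenyl)propane-1,3-dione F2.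
- Cyclodehydration through its single free hydroxyl (H2SO4 cat., AcOH, 95 °C) should give 5,6,7,2',3',4',5'-heptamethoxyflavone F3.
- BCl3 (1.2 equiv, CH2Cl2, −78 to 0 °C), guided by chelation to the C4 carbonyl, should cleave only the C5 methyl ether and give 10.
- In this variant the O1–C8a bond is bought with the phenol, and steps 4 and 5 are not needed.

Step 3. The lithium phenoxides, mainly the non-chelated one at C6, may be O-aroylated in competition with C-acylation; the trianion may be poorly soluble; the free catechol diketone may be air-oxidized or cyclodehydrated during work-up. The fallback sets out from acetophenone 5 and comes back at diketone 7.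
- Both phenols would be benzylated (BnBr, K2CO3, DMF, 60 °C) to 2,3-bis(benzyloxy)-4-methoxyacetophenone F4.
- Its lithium enolate (LiN(SiMe3)2, 2.2 equiv, THF, −78 °C) would be acylated with 4 to give 1-[2,3-bis(benzyloxy)-4-methoxyphenyl]-3-(2,3,4,5-tetramethoxyphenyl)propane-1,3-dione F5.
- Hydrogenolysis under neutral conditions (H2, Pd/C, EtOAc, rt) should free the catechol and give 7.

Step 5. Methylation may spread to the chelated C5 hydroxyl, or the catechol may be air-oxidized under base before it is alkylated. The fallback sets out from 9 and comes back at 10.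
- Exhaustive methylation (MeI in excess, K2CO3, acetone, reflux) would give 5,6,7,2',3',4',5'-heptamethoxyflavone F6, the same substance as F3.
- Chelation-controlled cleavage of the C5 methyl ether with BCl3 (1.2 equiv, CH2Cl2, −78 to 0 °C) should then restore the C5 hydroxyl and give 10.

**Further compounds**

F1 | step 4 | 6'-hydroxy-2',3',4'-trimethoxyacetophenone | CC(=O)c1c(O)cc(OC)c(OC)c1OC
F2 | step 4 | 1-(6-hydroxy-2,3,4-trimethoxyphenyl)-3-(2,3,4,5-tetramethoxyphenyl)propane-1,3-dione | COc1cc(O)c(C(=O)CC(=O)c2cc(OC)c(OC)c(OC)c2OC)c(OC)c1OC
F3 | step 4 | 5,6,7,2',3',4',5'-heptamethoxyflavone | COc1cc(-c2cc(=O)c3c(OC)c(OC)c(OC)cc3o2)c(OC)c(OC)c1OC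
F4 | step 3 | 2,3-bis(benzyloxy)-4-methoxyacetophenone | COc1ccc(C(C)=O)c(OCc2ccccc2)c1OCc1ccccc1
F5 | step 3 | 1-[2,3-bis(benzyloxy)-4-methoxyphenyl]-3-(2,3,4,5-tetramethoxyphenyl)propane-1,3-dione | COc1ccc(C(=O)CC(=O)c2cc(OC)c(OC)c(OC)c2OC)c(OCc2ccccc2)c1OCc1ccccc1
F6 | step 5 | 5,6,7,2',3',4',5'-heptamethoxyflavone | COc1cc(-c2cc(=O)c3c(OC)c(OC)c(OC)cc3o2)c(OC)c(OC)c1OC
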